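| flask | J | G | remark | time |
|---|---|---|---|---|
| amber | 0.050 M | 1 equiv | run made earlier |  |
| teal | 0.050 M | 1.7 equiv | run made earlier |  |
| blue | 0.050 M | 1.8 equiv | run made earlier |  |
| Sunday's | 0.050 M | 1.20 equiv |  | 25 min |
| Thursday's | 0.050 M | 2.40 equiv |  | 25 min |

| run | time / min | D / % | E / % | J / % |
|---|---|---|---|---|
| amber | 2.00 | 10.2 | 0 | 68.1 |
| amber | 5.00 | 16.9 | 1.0 | 50.6 |
| amber | 10.0 | 20.7 | 2.7 | 45.5 |
| amber | 25.0 | 24.4 | 3.1 | 43.4 |
| teal | 3.00 | 21.2 | 1.2 | 53.1 |
| teal | 8.00 | 30.5 | 4.5 | 37.2 |
| teal | 15.0 | 32.5 | 6.8 | 35.9 |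
| teal | 25.0 | 34.9 | 7.8 | 35.1 |
| blue | 6.00 | 27.7 | 3.1 | 39.3 |
| blue | 12.0 | 33.1 | 6.9 | 35.2 |
| blue | 20.0 | 35.0 | 7.6 | 33.7 |
| blue | 25.0 | 35.2 | 7.6 | 32.7 |

(scatter of a reading: 0.5 percentage points)

- a reading or a percentage of E counts all its forms, free or not
- a reading of J is of its free form alone

1. which of these there is most of at the end, counted by the J in it, Sunday's (E / J / D)
2. which of these there is most of at the end, counted by the J in it, Thursday's (E / J / D)
3. the largest of these amounts at the end, in percent of the J charged, Sunday's
4. the largest of these amounts at the end, in percent of the J charged, Thursday's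

- At early times J + D + E already falls short of the charge: amber lacks 21.7% at 2.00 min. So J seems to sit partly in an unseen form.
- Call the pool everything not yet D or E. Free J is a nearly constant share of it at the end: 0.594 on average. Freeze that share.
- Then the pool falls as the time integral of c(G). Blue stalls at 57.2%, though its products took 28.0% of the G charge. So G seems to die another way. If that loss is first order, the integral scales with the charge.
- This gives one number, the reach per equivalent: ln(charge/final pool) divided by the equivalents of G, at c(J) 0.050 M. You read 0.322, 0.328 and 0.310, mean 0.320.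
- Is one number enough? Not quite. The split needs the frozen share, and E needs a second reading: E is about 0.418 times the square of the converted fraction. Thursday's loading also lies beyond the runs.
- My reckoning for Sunday's: J 40.5%, D 27.6%. For Thursday's: J 27.6%, D 41.6%.
- The forecast, holding that “G dies by a parallel route”, names J at 40.5% for Sunday's and D at 40% for Thursday's, the latter below my D.
- Sunday's flask gives J at 40.6%. Thursday's flask gives D at 39.8%.

    J + G → D + X (k = 1.53 M⁻¹ min⁻¹)
    J ⇌ L (K = 0.676, k = 0.176 min⁻¹)
    G + D → E + X (k = 0.679 M⁻¹ min⁻¹)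
    G → Z (k = 0.113 min⁻¹)
    Q ⇌ E, rate k5*(cs5 - [E]) while solid is left; crystals form when [E] > cs5 (solubility = 41.0 mM, k = 1.84 min⁻¹)

- On Thursday's, J + G → D + X had 92% of its turnover behind it at 12.5 min, while G → Z had 55% at 5.00 min. Thursday's G ended at 2.3% of its charge, less than the 28% of J. Thursday's own reach per equivalent is 0.320. At 1.40 equiv, the reach gives J 38.0%, and that neighbour flask holds 38.0%.

The earlier runs and the new flask were computed for substances that don't exist, noise included.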